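**Retrosynthetic overview**
1. Numbering: ring B = C1 (exocyclic CH2), C2, C3, C7 (isopropyl), C8, C9 (O-enoate); ring A = C2, C3, C4 (carries carbinol C10), C5 (C=O), C6 (O-acyl).
2. The plan rests on the ring A ketol C5(=O)–C4–C10(OH) with its syn C4/C10 relation. It is carried as a 2-isoxazoline (C5=N–O–C10) and released last by N–O cleavage, after the C6 and C9 esters, the C9–O bond (allylic oxidation) and C1=CH2 (olefination of a C1 ketone) are taken back.
3. Key disconnection: C4–C5 and O–C10, an intramolecular nitrile oxide–alkene (3+2) cycloaddition of a C5 nitrile oxide (from the aldoxime on C6) onto a (Z)-propenyl group on C3. It closes ring A and the isoxazoline together on a finished ring B.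
4. The oxime goes back to a trans-2,3-disubstituted cyclohexanone: C2–C6 by a syn aldol with dimethoxyacetaldehyde, C3–C4 by cuprate addition to (S)-cryptone, itself made from 3-methylbutanal and methyl vinyl ketone.
5. Ring order: ring B (step 2), then ring A with the isoxazoline (step 8); the heterocycle is opened in step 14.

Key step: step 8

Remark: atom labels C1–C10 in the text follow the numbering above; systematic names use their own locants.
Assumption: 2,2-dimethoxyacetaldehyde is sold as an aqueous solution; step 4 takes the water-free monomer to be available from it by extraction into CH2Cl2, drying and distillation just before use.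

**Route**

Step 1
Reactants: 1 3-methylbutanal; 2 but-3-en-2-one
Product: 3 (2S)-5-oxo-2-(propan-2-yl)hexanal
Conditions: (S)-2-[methoxy(diphenyl)methyl]pyrrolidine (5 mol%), ethyl 3,4-dihydroxybenzoate (20 mol%), neat, 4 °C
Reagents that add atoms: none
Why: Amine-catalysed (enamine) Michael addition of an aldehyde to an enone, in which the diphenyl(methoxy)methyl arm of the (S)-pyrrolidine shields one face of the nucleophilic carbon, so the enone should add to the open face and set the isopropyl-bearing centre as S.

Step 2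
Reactants: 3 (2S)-5-oxo-2-(propan-2-yl)hexanal
Product: 5 (4S)-4-(propan-2-yl)cyclohex-2-en-1-one [(S)-cryptone], via aldol ketol 4 (not isolated)
Conditions: LiOH, i-PrOH, rt
Reagents that add atoms: none
Why: Intramolecular aldol condensation in which the methyl ketone enolate closes the six-membered ring onto the aldehyde and ketol 4 loses water by E1cB; the stereocentre becomes C4 of the enone (the later C7) without being touched, and the mild base should keep its enolisation at the aldehyde stage short.

Step 3
Reactants: 5 (S)-cryptone; 6 (1Z)-1-bromoprop-1-ene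
Product: 9 trimethyl{[(3S,4S)-4-(propan-2-yl)-3-[(1Z)-prop-1-en-1-yl]cyclohex-1-en-1-yl]oxy}silane, via (Z)-prop-1-enyllithium 7 (not isolated), via lithium di[(Z)-prop-1-enyl]cuprate 8 (not isolated)
Conditions: 6 (2.4 equiv), t-BuLi (4.8 equiv), Et2O, −78 °C; CuI (1.2 equiv), −40 °C; 5, TMSCl (2 equiv), −78 → −40 °C; Et3N, pentane, cold aq NaHCO3
Reagents that add atoms: chlorotrimethylsilane, C[Si](C)(C)Cl
Why: Bromine–lithium exchange keeps the Z geometry, and the lithium diorganocuprate adds 1,4 to the 4-substituted cyclohexenone on the face anti to the isopropyl group (C3 set trans to C7), while the silyl chloride speeds the conjugate addition and fixes the enolate as the C1–C2 enol silane.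

Step 4
Reactants: 9 enol silane; 10 2,2-dimethoxyacetaldehyde
Product: 13 (2S,3S,4S)-2-[(1S)-1-hydroxy-2,2-dimethoxyethyl]-4-(propan-2-yl)-3-[(1Z)-prop-1-en-1-yl]cyclohexan-1-one, via lithium enolate 11 (not isolated), via chlorozirconocene enolate 12 (not isolated)
Conditions: MeLi (1.05 equiv), THF, 0 °C; (C5H5)2ZrCl2 (1.1 equiv), −78 °C; 10 (1.5 equiv), −78 → −40 °C; aq NH4Cl
Reagents that add atoms: none
Why: Regiospecific enolate release from the enol silane, transmetalation and a zirconium-enolate aldol addition, a reaction that gives syn aldols from either enolate geometry (here from the ring-locked enolate through a boat-like closed transition state), which sets C6 (S) syn to C2, while the aldehyde approaches C2 anti to the neighbouring C3 propenyl group and so sets C2 (S) trans to C3.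

Step 5
Reactants: 13 syn aldol
Product: 14 (2S,3S,4S)-2-[(1S)-1-{[tert-butyl(dimethyl)silyl]oxy}-2,2-dimethoxyethyl]-4-(propan-2-yl)-3-[(1Z)-prop-1-en-1-yl]cyclohexan-1-one
Conditions: TBSOTf, 2,6-lutidine, CH2Cl2, −78 °C
Reagents that add atoms: tert-butyldimethylsilyl trifluoromethanesulfonate, CC(C)(C)[Si](C)(C)OS(=O)(=O)C(F)(F)F
Why: Silyl triflate silylation of a hindered secondary alcohol with a weak, non-nucleophilic base at low temperature, under which neither retro-aldol cleavage nor enol silylation of the C1 ketone should compete and no stereocentre is touched.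

Step 6
Reactants: 14 silyl ether acetal
Product: 15 (2S,3S,4S)-2-[(1S)-1-{[tert-butyl(dimethyl)silyl]oxy}-2-oxoethyl]-4-(propan-2-yl)-3-[(1Z)-prop-1-en-1-yl]cyclohexan-1-one
Conditions: TFA/H2O (1:1), CHCl3, 0 °C
Reagents that add atoms: water, O
Why: Acid-catalysed acetal hydrolysis, in which the dimethyl acetal should be cleaved well before a secondary silyl ether flanked by two electron-poor carbons, and the cold acidic medium leaves the C2 and C6 centres unenolised.

Step 7
Reactants: 15 keto aldehyde
Product: 16 (2S,3S,4S)-2-[(1S,2E)-1-{[tert-butyl(dimethyl)silyl]oxy}-2-(hydroxyimino)ethyl]-4-(propan-2-yl)-3-[(1Z)-prop-1-en-1-yl]cyclohexan-1-one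
Conditions: NH2OH·HCl (1.05 equiv), NaOAc, MeOH, 0 °C
Reagents that add atoms: hydroxylamine hydrochloride, NO.Cl
Why: Oxime condensation, in which the unhindered electron-poor aldehyde should react with one equivalent of buffered hydroxylamine far faster than the doubly branched ring ketone; the E/Z ratio of the aldoxime does not matter for step 8.

Step 8
Reactants: 16 aldoxime
Product: 19 isoxazoline-fused trans-hydrindan-1-one (C6 OTBS; 2S,3R,4R,6S,7S,10R), via hydroximoyl chloride 17 (not isolated), via nitrile oxide 18 (not isolated)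
Conditions: aq NaOCl (5%), CH2Cl2, 0 °C → rt, slow addition, 0.01 M
Reagents that add atoms: none
Why: Hypochlorite chlorinates the aldoxime to hydroximoyl chloride 17, which loses HCl in the basic two-phase medium to give nitrile oxide 18, and this dipole adds across the (Z)-propenyl group in a concerted, suprafacial (3+2) cycloaddition that forms C4–C5 and O–C10. The closest known reaction type is the intramolecular nitrile oxide–alkene cycloaddition of alkenyl aldoximes to cyclopentane-fused 2-isoxazolines. Ring A closes through the C4–C5 bond in a 5-exo mode (the dipole carbon C5 attacks the nearer alkene carbon C4 and C10 stays outside ring A), and the isoxazoline ring (C4, C5, N, O, C10) closes in the same event through O–C10 as the five-membered ring of the cycloaddition itself. C10 is controlled by the Z geometry of the alkene, which is carried over as the cis relation of C3 and the methyl group on the isoxazoline (syn C4/C10), and C4 is controlled by allylic 1,3-strain: C3–H lies in the plane of the Z-propenyl group, so C2 with its tethered dipole sits over one alkene face and C7 under the other, which gives H4 trans to H3. The trans ring fusion is not at stake, because the C2 and C3 substituents are already trans and diequatorial, a spacing that a five-membered ring can span. The step needs cyclisation to outrun dimerisation of the nitrile oxide to a furoxan and chlorination next to the ketone, which slow addition of the oxidant at high dilution, the short tether and the absence of any other alkene should secure.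

Step 9
Reactants: 19 isoxazoline ketone
Product: 21 C1-methylene isoxazoline (C6 OTBS; 2R,3S,4R,6S,7S,10R), via oxaphosphetane 20 (not isolated)
Conditions: Ph3PCH3Br, KOt-Bu, THF, 0 °C → rt
Reagents that add atoms: methyltriphenylphosphonium bromide, C[P+](c1ccccc1)(c1ccccc1)c1ccccc1.[Br-]
Why: Wittig methylenation, in which the unstabilised ylide should add to the C1 ketone faster than it enolises it, so that the C2 centre (both carbon substituents already equatorial) and the β-silyloxy group are kept and the isoxazoline is left alone.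

Step 10
Reactants: 21 methylene compound
Product: 24 axial C9 allylic alcohol (C6 OTBS; 2R,3S,4R,6S,7S,9R,10R), via allylseleninic acid 22 (not isolated), via divalent-selenium ester 23 (not isolated)
Conditions: SeO2 (0.5 equiv), t-BuOOH (2 equiv), CH2Cl2, 0 °C → rt
Reagents that add atoms: selenium dioxide, O=[Se]=O; tert-butyl hydroperoxide, CC(C)(C)OO
Why: SeO2 allylic oxidation, in which the ene reaction at the exocyclic CH2 takes the axial hydrogen of the ring methylene C9 in preference to the ring-fusion methine C2–H, and the [2,3]-sigmatropic shift of 22 restores the exocyclic alkene and delivers oxygen to the same axial face, so that hydrolysis of 23 should give the axial C9 alcohol (R).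

Step 11
Reactants: 24 C9 alcohol; 25 (2E)-3-methylpent-2-enoic acid
Product: 27 C9 (E)-3-methylpent-2-enoate (C6 OTBS), via mixed anhydride 26 (not isolated)
Conditions: 25, 2,4,6-trichlorobenzoyl chloride, Et3N, THF, rt; then 24, DMAP, toluene, rt
Reagents that add atoms: none
Why: Yamaguchi esterification, in which DMAP passes the enoyl group of mixed anhydride 26 to the hindered axial alcohol with retention at C9, and forming the anhydride before alcohol and DMAP are added should limit base-induced deconjugation or E/Z scrambling of the enoate.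

Step 12
Reactants: 27 silyl ether ester
Product: 28 C6 alcohol C9 enoate
Conditions: HF·pyridine, pyridine, THF, 0 °C → rt
Reagents that add atoms: none
Why: Fluoride-driven cleavage of the silyl ether by buffered HF, a mildly acidic, non-basic reagent to which the enoate, the isoxazoline and the exocyclic alkene should be stable, with no acyl shift possible between the remote C9 and C6 oxygens.

Step 13
Reactants: 28 C6 alcohol; 29 (2R)-2-methylbutanoic acid
Product: 31 C6 (R)-2-methylbutanoate C9 (E)-3-methylpent-2-enoate isoxazoline, via O-acylisourea 30 (not isolated)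
Conditions: DCC, DMAP (10 mol%), CH2Cl2, 0 °C → rt
Reagents that add atoms: none
Why: Steglich esterification through 30, which acylates the secondary C6 alcohol with retention at C6 and, with no ketene-forming base present, should leave the α-centre of the (R)-acid intact.

Step 14
Reactants: 31 diester isoxazoline
Product: 33 CNP0224363.2 (target), via β-hydroxy imine 32 (not isolated)
Conditions: Mo(CO)6, MeCN/H2O (10:1), 80 °C
Reagents that add atoms: water, O
Why: Reductive N–O cleavage of a 2-isoxazoline by zerovalent molybdenum gives 32, whose hydrolysis frees the C5 ketone; the C10–O and C4–C5 bonds are not broken, so the syn C4/C10 relation from step 8 passes into the ketol, and the near-neutral medium should spare both esters, the alkenes and the enolisable C4 and C6 centres.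

**Compound list**
1 | 3-methylbutanal | CC(C)CC=O | starting material
2 | but-3-en-2-one (methyl vinyl ketone) | CC(=O)C=C | starting material
3 | (2S)-5-oxo-2-(propan-2-yl)hexanal | O=C[C@H](C(C)C)CCC(C)=O | intermediate
4 | (4S)-3-hydroxy-4-(propan-2-yl)cyclohexan-1-one, aldol ketol, carbinol epimers, formed in situ | O=C1CC(O)[C@H](C(C)C)CC1 | intermediate
5 | (4S)-4-(propan-2-yl)cyclohex-2-en-1-one, (S)-cryptone | O=C1C=C[C@H](C(C)C)CC1 | intermediate
6 | (1Z)-1-bromoprop-1-ene | C/C=C\Br | starting material
7 | (1Z)-prop-1-en-1-yllithium, formed in situ | C/C=C\[Li] | intermediate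
8 | lithium di[(1Z)-prop-1-en-1-yl]cuprate, formed in situ | [Li+].C/C=C\[Cu-]/C=C\C | intermediate
9 | trimethyl{[(3S,4S)-4-(propan-2-yl)-3-[(1Z)-prop-1-en-1-yl]cyclohex-1-en-1-yl]oxy}silane | C[Si](C)(C)OC1=C[C@@H](/C=C\C)[C@H](C(C)C)CC1 | intermediate
10 | 2,2-dimethoxyacetaldehyde | COC(OC)C=O | starting material
11 | lithium (3S,4S)-4-(propan-2-yl)-3-[(1Z)-prop-1-en-1-yl]cyclohex-1-en-1-olate, formed in situ | [Li]OC1=C[C@@H](/C=C\C)[C@H](C(C)C)CC1 | intermediate
12 | chlorobis(cyclopentadienyl)zirconium enolate of the same ketone, formed in situ | Cl[Zr](OC1=C[C@@H](/C=C\C)[C@H](C(C)C)CC1)(C1C=CC=C1)C1C=CC=C1 | intermediate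
13 | (2S,3S,4S)-2-[(1S)-1-hydroxy-2,2-dimethoxyethyl]-4-(propan-2-yl)-3-[(1Z)-prop-1-en-1-yl]cyclohexan-1-one | O=C1CC[C@@H](C(C)C)[C@H](/C=C\C)[C@H]1[C@H](O)C(OC)OC | intermediate
14 | (2S,3S,4S)-2-[(1S)-1-{[tert-butyl(dimethyl)silyl]oxy}-2,2-dimethoxyethyl]-4-(propan-2-yl)-3-[(1Z)-prop-1-en-1-yl]cyclohexan-1-one | O=C1CC[C@@H](C(C)C)[C@H](/C=C\C)[C@H]1[C@H](O[Si](C)(C)C(C)(C)C)C(OC)OC | intermediate
15 | (2S,3S,4S)-2-[(1S)-1-{[tert-butyl(dimethyl)silyl]oxy}-2-oxoethyl]-4-(propan-2-yl)-3-[(1Z)-prop-1-en-1-yl]cyclohexan-1-one | O=C1CC[C@@H](C(C)C)[C@H](/C=C\C)[C@H]1[C@H](O[Si](C)(C)C(C)(C)C)C=O | intermediate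
16 | (2S,3S,4S)-2-[(1S,2E)-1-{[tert-butyl(dimethyl)silyl]oxy}-2-(hydroxyimino)ethyl]-4-(propan-2-yl)-3-[(1Z)-prop-1-en-1-yl]cyclohexan-1-one (key-step precursor) | O=C1CC[C@@H](C(C)C)[C@H](/C=C\C)[C@H]1[C@H](O[Si](C)(C)C(C)(C)C)/C=N/O | intermediate
17 | hydroximoyl chloride of 16 (C5 carries Cl; side-chain centre S), formed in situ | O=C1CC[C@@H](C(C)C)[C@H](/C=C\C)[C@H]1[C@H](O[Si](C)(C)C(C)(C)C)C(Cl)=NO | intermediate
18 | nitrile oxide of 16 (C5≡N–O), formed in situ | O=C1CC[C@@H](C(C)C)[C@H](/C=C\C)[C@H]1[C@H](O[Si](C)(C)C(C)(C)C)C#[N+][O-] | intermediate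
19 | isoxazoline-fused trans-hydrindan-1-one: C1 ketone, C6 OTBS, 2-isoxazoline C5=N–O–C10 fused across C4–C5, methyl on C10, isopropyl on C7; C2 S, C3 R, C4 R, C6 S, C7 S, C10 R (key-step product) | O=C1[C@H]2[C@@H]([C@H]3[C@@H](C)ON=C3[C@H]2O[Si](C)(C)C(C)(C)C)[C@H](C(C)C)CC1 | intermediate
20 | spiro-oxaphosphetane at C1 of 19 (C1–O–PPh3–CH2 ring), formed in situ | C1P(c2ccccc2)(c2ccccc2)(c2ccccc2)OC14[C@H]2[C@@H]([C@H]3[C@@H](C)ON=C3[C@H]2O[Si](C)(C)C(C)(C)C)[C@H](C(C)C)CC4 | intermediate
21 | C1-methylene analogue of 19; C2 R, C3 S, C4 R, C6 S, C7 S, C10 R | C=C1[C@H]2[C@@H]([C@H]3[C@@H](C)ON=C3[C@H]2O[Si](C)(C)C(C)(C)C)[C@H](C(C)C)CC1 | intermediate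
22 | allylseleninic acid: C1=C9 alkene, CH2–Se(=O)OH on C1, formed in situ | O=[Se](O)CC=1[C@H]2[C@@H]([C@H]3[C@@H](C)ON=C3[C@H]2O[Si](C)(C)C(C)(C)C)[C@H](C(C)C)CC=1 | intermediate
23 | divalent-selenium ester C9–O–Se–OH of alcohol 24, formed in situ | C=C1[C@H]2[C@@H]([C@H]3[C@@H](C)ON=C3[C@H]2O[Si](C)(C)C(C)(C)C)[C@H](C(C)C)C[C@H]1O[Se]O | intermediate
24 | C9 axial allylic alcohol of 21; C2 R, C3 S, C4 R, C6 S, C7 S, C9 R, C10 R | C=C1[C@H]2[C@@H]([C@H]3[C@@H](C)ON=C3[C@H]2O[Si](C)(C)C(C)(C)C)[C@H](C(C)C)C[C@H]1O | intermediate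
25 | (2E)-3-methylpent-2-enoic acid | OC(=O)/C=C(\C)CC | starting material
26 | (2E)-3-methylpent-2-enoic 2,4,6-trichlorobenzoic anhydride, formed in situ | O=C(OC(=O)/C=C(\C)CC)c1c(Cl)cc(Cl)cc1Cl | intermediate
27 | C9 (2E)-3-methylpent-2-enoate of 24 (C6 OTBS) | C=C1[C@H]2[C@@H]([C@H]3[C@@H](C)ON=C3[C@H]2O[Si](C)(C)C(C)(C)C)[C@H](C(C)C)C[C@H]1OC(=O)/C=C(\C)CC | intermediate
28 | C6 alcohol of 27 (C6 S) | C=C1[C@H]2[C@@H]([C@H]3[C@@H](C)ON=C3[C@H]2O)[C@H](C(C)C)C[C@H]1OC(=O)/C=C(\C)CC | intermediate
29 | (2R)-2-methylbutanoic acid | OC(=O)[C@H](C)CC | starting material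
30 | O-[(2R)-2-methylbutanoyl]-N,N'-dicyclohexylisourea, formed in situ | C1CCCCC1N=C(NC1CCCCC1)OC(=O)[C@H](C)CC | intermediate
31 | C6 (2R)-2-methylbutanoate, C9 (2E)-3-methylpent-2-enoate isoxazoline; C2 R, C3 S, C4 R, C6 S, C7 S, C9 R, C10 R | C=C1[C@H]2[C@@H]([C@H]3[C@@H](C)ON=C3[C@H]2OC(=O)[C@H](C)CC)[C@H](C(C)C)C[C@H]1OC(=O)/C=C(\C)CC | intermediate
32 | β-hydroxy imine: C5=NH, C10 OH, both esters in place, formed in situ | C=C1[C@H]2[C@@H]([C@@H]([C@@H](C)O)C(=N)[C@H]2OC(=O)[C@H](C)CC)[C@H](C(C)C)C[C@H]1OC(=O)/C=C(\C)CC | intermediate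
33 | CNP0224363.2; C2 R, C3 S, C4 S, C6 S, C7 S, C9 R, C10 R, (2R)-2-methylbutanoate on C6, (2E)-3-methylpent-2-enoate on C9 | C=C1[C@H]2[C@@H]([C@@H]([C@@H](C)O)C(=O)[C@H]2OC(=O)[C@H](C)CC)[C@H](C(C)C)C[C@H]1OC(=O)/C=C(\C)CC | target

**Step count**
Total: 14 steps. Longest linear sequence: 14 steps (from 1 and 2 to 33).

**Steps most likely to fail and fallbacks**

Step 4. The zirconium aldol may give poor syn/anti control, or the water-free aldehyde may oligomerise or hydrate before it reacts. The fallback sets out from enol silane 9 and comes back to the route at keto aldehyde 15. A TiCl4-mediated Mukaiyama aldol addition of 9 to ethyl glyoxylate (CH2Cl2, −78 °C) would be used; its open transition state should favour the syn adduct for a cyclohexanone-derived enol silane and again places the electrophile anti to the C3 propenyl group, giving the α-hydroxy ester F1. Silylation with TBSOTf and 2,6-lutidine would give the silyl ether F2. Reduction with i-Bu2AlH would take both the ester and the ring ketone to the diol F3 (mixture at C1). Dess–Martin oxidation of both hydroxyl groups would give 15. This also avoids the acetal hydrolysis of step 6.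

Step 8. The nitrile oxide may dimerise to the furoxan, or the oxidant may chlorinate elsewhere, faster than the ring closes. The fallback sets out from oxime 16 and comes back at isoxazoline 19. Heating 16 in toluene (sealed tube, 140–160 °C) should tautomerise the oxime to its N–H nitrone, which adds to the same alkene face in an intramolecular oxime–olefin (3+2) cycloaddition to give the cis-fused N–H isoxazolidine F4. N-Chlorination with N-chlorosuccinimide and loss of HCl with Et3N, which can only form the C5=N bond, would then give 19 without a free nitrile oxide being present.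

Step 10. The ene reaction may take the ring-fusion C2–H instead of C9–H, the alcohol may be over-oxidised to the enone, or oxygen may be delivered to the wrong face. The fallback sets out from ketone 19 and comes back at alcohol 24. Kinetic deprotonation at the C9 methylene (LiN(i-Pr)2, TMSCl, THF, −78 °C) would give the C1–C9 enol silane F5. Rubottom oxidation (m-CPBA, NaHCO3, CH2Cl2, then dilute acid), with the peracid expected on the ring face away from the C6 silyloxy group, would give the axial α-hydroxy ketone F6. Wittig methylenation of F6 with an excess of Ph3P=CH2 would give 24, so the C9 oxygen is installed by enolate oxidation before the alkene exists.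

**Further compounds**
F1 | step 4 | ethyl (2S)-2-hydroxy-2-[(1S,5S,6S)-2-oxo-5-(propan-2-yl)-6-[(1Z)-prop-1-en-1-yl]cyclohexyl]acetate | O=C1CC[C@@H](C(C)C)[C@H](/C=C\C)[C@H]1[C@H](O)C(=O)OCC
F2 | step 4 | ethyl (2S)-2-{[tert-butyl(dimethyl)silyl]oxy}-2-[(1S,5S,6S)-2-oxo-5-(propan-2-yl)-6-[(1Z)-prop-1-en-1-yl]cyclohexyl]acetate | O=C1CC[C@@H](C(C)C)[C@H](/C=C\C)[C@H]1[C@H](O[Si](C)(C)C(C)(C)C)C(=O)OCC
F3 | step 4 | 2-[(1S)-1-{[tert-butyl(dimethyl)silyl]oxy}-2-hydroxyethyl]-4-(propan-2-yl)-3-[(1Z)-prop-1-en-1-yl]cyclohexan-1-ol, ring configuration as in F2, mixture of C1 carbinol epimers | OC1CC[C@@H](C(C)C)[C@H](/C=C\C)[C@H]1[C@H](O[Si](C)(C)C(C)(C)C)CO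
F4 | step 8 | cis-fused N–H isoxazolidine: 19 with C5–H and N–H in place of C5=N | O=C1[C@H]2[C@@H]([C@H]3[C@@H](C)ON[C@H]3[C@H]2O[Si](C)(C)C(C)(C)C)[C@H](C(C)C)CC1
F5 | step 10 | C1–C9 trimethylsilyl enol ether of ketone 19 | C[Si](C)(C)OC=1[C@H]2[C@@H]([C@H]3[C@@H](C)ON=C3[C@H]2O[Si](C)(C)C(C)(C)C)[C@H](C(C)C)CC=1
F6 | step 10 | (9R)-9-hydroxy derivative of ketone 19, axial C9 OH | O=C1[C@H]2[C@@H]([C@H]3[C@@H](C)ON=C3[C@H]2O[Si](C)(C)C(C)(C)C)[C@H](C(C)C)C[C@H]1O
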